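**Strategy.** Ring B is cut at C5–C6 and C8–C9. Ring A then carries both electrophiles on the quaternary C10, the C5 ketone and a C9 acyl chloride, and C6–C7–C8 with C17 arrive as the lithium dienolate of methyl 4-methoxycrotonate. In one operation the dienolate is C-acylated at its α-carbon (C8–C9) and the extended enolate condenses through its γ-carbon with the hindered ring ketone (C5–C6). The step exploits the 1,3-placement of C5 and C9 across C10, which also blocks aromatisation, so a cyclohexadienone with the C6 oxygen, the C7=C8 alkene and C17 results. C9, C5 and C6 are set later from the ring B face opposite the C10 methyl.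

Key step: step 6

Remark: atoms are numbered as in labdanes (C1–C10 decalin, C11–C16 side chain, C17 on C8, C18/C19 on C4, C20 on C10); but-1-en-3-yne is assumed to be purchasable as a solution.

Step 1
Reactants: 1 2,2,6-trimethylcyclohexan-1-one (racemic); 2 allyl chloroformate
Product: 3 allyl 2,6,6-trimethylcyclohex-1-en-1-yl carbonate
Conditions: LiN(SiMe3)2, THF, −78 °C; then 2, −78 → 0 °C
Reagents that add atoms: none
Why: Only the C10 enolate can form (the other α-carbon is quaternary), and O-acylation by the chloroformate should give the allyl enol carbonate; no stereocentre is formed.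

Step 2
Reactants: 3 allyl 2,6,6-trimethylcyclohex-1-en-1-yl carbonate
Product: 4 (S)-2-allyl-2,6,6-trimethylcyclohexan-1-one
Conditions: Pd2(dba)3 (cat.), (S)-t-Bu-PHOX (cat.; the ligand enantiomer that gives the S ketone), THF, 25 °C
Reagents that add atoms: none
Why: Palladium-catalysed decarboxylative asymmetric allylic alkylation (Tsuji allylation) should join the π-allyl fragment to one face of the tetrasubstituted enolate under control of the chiral phosphinooxazoline ligand, setting the quaternary C10 as S.

Step 3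
Reactants: 4 (S)-2-allyl-2,6,6-trimethylcyclohexan-1-one
Product: 5 (S)-2,2,6-trimethyl-6-[(E)-prop-1-en-1-yl]cyclohexan-1-one
Conditions: RuHCl(CO)(PPh3)3 (cat.), toluene, 80 °C
Reagents that add atoms: none
Why: Ruthenium hydride alkene isomerisation (hydrometalation/β-hydride elimination) should move the terminal alkene to the more stable E-disubstituted position; C10 has no hydrogen and cannot epimerise.

Step 4
Reactants: 5 (S)-2,2,6-trimethyl-6-[(E)-prop-1-en-1-yl]cyclohexan-1-one
Product: 6 (R)-1,3,3-trimethyl-2-oxocyclohexane-1-carboxylic acid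
Conditions: RuCl3 (cat.), NaIO4, CCl4–MeCN–H2O, 0 → 25 °C
Reagents that add atoms: sodium periodate, [Na+].[O-]I(=O)(=O)=O; water, O
Why: RuO4 generated in situ should cleave the disubstituted alkene oxidatively to the C9 carboxylic acid; the non-enolisable ketone and C10 are untouched (the descriptor changes only through priorities).

Step 5
Reactants: 6 (R)-1,3,3-trimethyl-2-oxocyclohexane-1-carboxylic acid
Product: 7 (R)-1,3,3-trimethyl-2-oxocyclohexane-1-carbonyl chloride
Conditions: (COCl)2, DMF (cat.), CH2Cl2, 0 → 25 °C; used crude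
Reagents that add atoms: oxalyl chloride, O=C(Cl)C(Cl)=O
Why: Acid chloride formation through Vilsmeier-type chloroiminium activation should proceed cold enough to avoid decarboxylation of the β-keto acid.

Step 6
Reactants: 7 (R)-1,3,3-trimethyl-2-oxocyclohexane-1-carbonyl chloride; 8 methyl (E)-4-methoxybut-2-enoate
Product: 11 methyl (8aR)-4-methoxy-5,5,8a-trimethyl-1-oxo-1,5,6,7,8,8a-hexahydronaphthalene-2-carboxylate, via keto diester 9 (not isolated), via aldol adduct 10 (not isolated)
Conditions: 8 (2.1 equiv), LiN(iPr)2 (2.1 equiv), THF–DMPU, −78 °C; add 7, −78 → 0 °C; then KOtBu (0.3 equiv), t-BuOH, 50 °C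
Reagents that add atoms: none
Why: The lithium dienolate of 8, formed by γ-deprotonation, should be C-acylated at its α-carbon by the acid chloride (crossed Claisen-type acylation, C8–C9), and the second dienolate equivalent deprotonates the β-keto ester 9 to a vinylogous enolate. This enolate can reach the ring ketone only through its γ-carbon, so a 6-(enolendo)-exo-trig vinylogous aldol addition closes ring B (C5–C6) to 10, and base-mediated E1cB loss of hydroxide gives the 2,4-cyclohexadienone 11. The closest known reaction types are the [3+3] cyclocondensations of 1,3-dinucleophiles with 1,3-dielectrophiles that give salicylates and the aldol condensations used to annulate 2,2,6-trimethylcyclohexanone derivatives; here the quaternary C10 stops the sequence before aromatisation. No stereocentre that survives is created (C5, C6 and C8 end as sp2 carbons), and C10 carries no hydrogen and is not touched. The step needs α- over γ- and C- over O-acylation, which the kinetic lithium dienolate at −78 °C should secure, and regioselective ring closure, which is enforced because ring A has no enolisable position and the α-carbon could only form a four-membered ring.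

Step 7
Reactants: 11 methyl (8aR)-4-methoxy-5,5,8a-trimethyl-1-oxo-1,5,6,7,8,8a-hexahydronaphthalene-2-carboxylate
Product: 12 methyl (8aS)-4-methoxy-5,5,8a-trimethyl-1-methylidene-1,5,6,7,8,8a-hexahydronaphthalene-2-carboxylate
Conditions: Zn, CH2Br2, TiCl4, THF–CH2Cl2, 0 → 25 °C
Reagents that add atoms: dibromomethane, BrCBr
Why: Takai–Lombardo methylenation with the non-basic zinc–titanium methylene reagent should convert the hindered, non-enolisable C9 ketone into the exocyclic C9=C11 methylene in preference to the ester; no stereocentre is involved.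

Step 8
Reactants: 13 but-1-en-3-yne
Product: 15 (1E)-1-iodo-2-methylbuta-1,3-diene, via dienylalane 14 (not isolated)
Conditions: AlMe3, Cp2ZrCl2 (cat.), CH2Cl2, 0 → 25 °C; then I2, THF, −30 → 0 °C
Reagents that add atoms: trimethylaluminium, C[Al](C)C; iodine, II
Why: Zirconium-catalysed carboalumination (Negishi) should add methyl and aluminium syn across the alkyne with methyl on the internal carbon, and iodinolysis with retention gives the E dienyl iodide carrying C12–C16.

Step 9
Reactants: 12 methyl (8aS)-4-methoxy-5,5,8a-trimethyl-1-methylidene-1,5,6,7,8,8a-hexahydronaphthalene-2-carboxylate; 15 (1E)-1-iodo-2-methylbuta-1,3-diene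
Product: 17 methyl (1S,8aS)-4-methoxy-5,5,8a-trimethyl-1-[(2E)-3-methylpenta-2,4-dien-1-yl]-1,5,6,7,8,8a-hexahydronaphthalene-2-carboxylate, via alkylborane 16 (not isolated)
Conditions: 9-BBN, THF, 0 → 25 °C; then 15, PdCl2(dppf), AsPh3, Cs2CO3, DMF–H2O, 25 °C
Reagents that add atoms: none
Why: Anti-Markovnikov hydroboration should place boron on C11 and deliver hydrogen to C9 from the ring B face opposite the C10 methyl (the usual approach next to an angular methyl), setting C9 as S, and the B-alkyl Suzuki–Miyaura coupling then forms C11–C12 with retention of the E geometry.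

Step 10
Reactants: 17 methyl (1S,8aS)-4-methoxy-5,5,8a-trimethyl-1-[(2E)-3-methylpenta-2,4-dien-1-yl]-1,5,6,7,8,8a-hexahydronaphthalene-2-carboxylate
Product: 18 methyl (1S,4aR,8aS)-5,5,8a-trimethyl-1-[(2E)-3-methylpenta-2,4-dien-1-yl]-4-oxo-1,4,4a,5,6,7,8,8a-octahydronaphthalene-2-carboxylate
Conditions: aqueous HCl (0.5 M), THF, 0 °C
Reagents that add atoms: water, O
Why: Enol ether hydrolysis (C5 protonation, hemiketal collapse) should unveil the C6 ketone conjugated with C7=C8; the epimerisable C5 settles as the trans-fused 5R isomer, and the cold, mild conditions are chosen to avoid γ-enolisation towards C9.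

Step 11
Reactants: 18 methyl (1S,4aR,8aS)-5,5,8a-trimethyl-1-[(2E)-3-methylpenta-2,4-dien-1-yl]-4-oxo-1,4,4a,5,6,7,8,8a-octahydronaphthalene-2-carboxylate
Product: 19 [(1S,4S,4aR,8aS)-4-hydroxy-5,5,8a-trimethyl-1-[(2E)-3-methylpenta-2,4-dien-1-yl]-1,4,4a,5,6,7,8,8a-octahydronaphthalen-2-yl]methanol
Conditions: iBu2AlH (excess), CH2Cl2, −78 → −20 °C; aqueous potassium sodium tartrate
Reagents that add atoms: none
Why: iBu2AlH should reduce the ester to the C17 alcohol and the enone carbonyl in 1,2-fashion, with hydride attacking C6 from the face opposite the axial C10 and C4 methyl groups to give the axial 6S alcohol cis to the C10 methyl.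

Step 12
Reactants: 19 [(1S,4S,4aR,8aS)-4-hydroxy-5,5,8a-trimethyl-1-[(2E)-3-methylpenta-2,4-dien-1-yl]-1,4,4a,5,6,7,8,8a-octahydronaphthalen-2-yl]methanol
Product: 20 [(1S,4S,4aR,8aS)-4-acetoxy-5,5,8a-trimethyl-1-[(2E)-3-methylpenta-2,4-dien-1-yl]-1,4,4a,5,6,7,8,8a-octahydronaphthalen-2-yl]methyl acetate
Conditions: Ac2O, pyridine, DMAP (cat.), CH2Cl2, 25 °C
Reagents that add atoms: acetic anhydride, CC(=O)OC(C)=O
Why: DMAP-catalysed acylation should esterify the primary and the hindered axial secondary alcohol without touching any stereocentre, giving the target (5R,6S,9S,10S in labdane numbering).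

**Compound list**

1 | 2,2,6-trimethylcyclohexan-1-one (racemic) | CC1CCCC(C)(C)C1=O | starting material
2 | allyl chloroformate | C=CCOC(Cl)=O | starting material
3 | allyl 2,6,6-trimethylcyclohex-1-en-1-yl carbonate | C=CCOC(=O)OC1=C(C)CCCC1(C)C | intermediate
4 | (S)-2-allyl-2,6,6-trimethylcyclohexan-1-one | C=CC[C@@]1(C)C(=O)C(C)(C)CCC1 | intermediate
5 | (S)-2,2,6-trimethyl-6-[(E)-prop-1-en-1-yl]cyclohexan-1-one | C/C=C/[C@@]1(C)C(=O)C(C)(C)CCC1 | intermediate
6 | (R)-1,3,3-trimethyl-2-oxocyclohexane-1-carboxylic acid | OC(=O)[C@@]1(C)C(=O)C(C)(C)CCC1 | intermediate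
7 | (R)-1,3,3-trimethyl-2-oxocyclohexane-1-carbonyl chloride | ClC(=O)[C@@]1(C)C(=O)C(C)(C)CCC1 | intermediate
8 | methyl (E)-4-methoxybut-2-enoate | COC/C=C/C(=O)OC | starting material
9 | methyl 4-methoxy-2-[(1S)-1,3,3-trimethyl-2-oxocyclohexane-1-carbonyl]but-3-enoate (C2 epimers, both enol ether geometries) | COC=CC(C(=O)OC)C(=O)[C@@]1(C)C(=O)C(C)(C)CCC1 | intermediate
10 | methyl (8aR)-4a-hydroxy-4-methoxy-5,5,8a-trimethyl-1-oxo-1,4,4a,5,6,7,8,8a-octahydronaphthalene-2-carboxylate (C4/C4a mixture) | O=C1C(C(=O)OC)=CC(OC)C2(O)C(C)(C)CCC[C@@]12C | intermediate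
11 | methyl (8aR)-4-methoxy-5,5,8a-trimethyl-1-oxo-1,5,6,7,8,8a-hexahydronaphthalene-2-carboxylate | O=C1C(C(=O)OC)=CC(OC)=C2C(C)(C)CCC[C@@]12C | intermediate
12 | methyl (8aS)-4-methoxy-5,5,8a-trimethyl-1-methylidene-1,5,6,7,8,8a-hexahydronaphthalene-2-carboxylate | C=C1C(C(=O)OC)=CC(OC)=C2C(C)(C)CCC[C@@]12C | intermediate
13 | but-1-en-3-yne | C=CC#C | starting material
14 | dimethyl[(1E)-2-methylbuta-1,3-dien-1-yl]alumane | C=C/C(C)=C/[Al](C)C | intermediate
15 | (1E)-1-iodo-2-methylbuta-1,3-diene | C=C/C(C)=C/I | intermediate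
16 | methyl (1S,8aS)-1-[(9-borabicyclo[3.3.1]nonan-9-yl)methyl]-4-methoxy-5,5,8a-trimethyl-1,5,6,7,8,8a-hexahydronaphthalene-2-carboxylate | C1CCC2CCCC1B2C[C@@H]3C(C(=O)OC)=CC(OC)=C4C(C)(C)CCC[C@@]34C | intermediate
17 | methyl (1S,8aS)-4-methoxy-5,5,8a-trimethyl-1-[(2E)-3-methylpenta-2,4-dien-1-yl]-1,5,6,7,8,8a-hexahydronaphthalene-2-carboxylate | C=C/C(C)=C/C[C@@H]1C(C(=O)OC)=CC(OC)=C2C(C)(C)CCC[C@@]12C | intermediate
18 | methyl (1S,4aR,8aS)-5,5,8a-trimethyl-1-[(2E)-3-methylpenta-2,4-dien-1-yl]-4-oxo-1,4,4a,5,6,7,8,8a-octahydronaphthalene-2-carboxylate | C=C/C(C)=C/C[C@@H]1C(C(=O)OC)=CC(=O)[C@@H]2C(C)(C)CCC[C@@]12C | intermediate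
19 | [(1S,4S,4aR,8aS)-4-hydroxy-5,5,8a-trimethyl-1-[(2E)-3-methylpenta-2,4-dien-1-yl]-1,4,4a,5,6,7,8,8a-octahydronaphthalen-2-yl]methanol | C=C/C(C)=C/C[C@@H]1C(CO)=C[C@H](O)[C@@H]2C(C)(C)CCC[C@@]12C | intermediate
20 | [(1S,4S,4aR,8aS)-4-acetoxy-5,5,8a-trimethyl-1-[(2E)-3-methylpenta-2,4-dien-1-yl]-1,4,4a,5,6,7,8,8a-octahydronaphthalen-2-yl]methyl acetate | C=C/C(C)=C/C[C@@H]1C(COC(C)=O)=C[C@H](OC(C)=O)[C@@H]2C(C)(C)CCC[C@@]12C | target

**Step count.** Total: 12 steps. Longest linear sequence: 11 steps (steps 1–7 and 9–12); step 8 is a one-step branch.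

**Steps most likely to fail and their fallbacks**

Step 6. The hindered acid chloride may acylate the dienolate on oxygen or twice, so that the vinylogous enolate needed for ring closure is not formed cleanly. The fallback sets out from 5 and returns at 11, making C8–C9 by an aldol addition to an unhindered aldehyde followed by oxidation instead of an acylation. Ozonolysis of 5 (O3, CH2Cl2, −78 °C; Me2S) should give (S)-1,3,3-trimethyl-2-oxocyclohexane-1-carbaldehyde F1. Addition of the lithium dienolate of 8 at −78 °C should give methyl 2-{hydroxy[(1S)-1,3,3-trimethyl-2-oxocyclohexyl]methyl}-4-methoxybut-3-enoate F2. Dess–Martin oxidation should give 9, now isolated, and KOtBu in t-BuOH at 50 °C should close it through 10 to 11.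

Step 7. The methylene reagent may add in conjugate fashion, or TiCl4 may cleave the acid-labile dienol ether, instead of the carbonyl being methylenated. The fallback sets out from 11 and returns at 12 by a Peterson olefination under basic, Lewis-acid-free conditions. Addition of Me3SiCH2Li/CeCl3 (THF, −78 °C) to the C9 ketone should give methyl (8aR)-1-hydroxy-4-methoxy-5,5,8a-trimethyl-1-[(trimethylsilyl)methyl]-1,5,6,7,8,8a-hexahydronaphthalene-2-carboxylate F3, and KH (THF, 0 °C) should eliminate it to 12.

Step 9. Transmetalation of the hindered B-alkyl group may be slow, so that protodeboronation or decomposition of the sensitive dienyl iodide takes over. The fallback sets out from 12 and returns at 17, building the diene by two olefinations instead of a cross-coupling. Hydroboration with 9-BBN as in the route gives 16, which is carbonylated (CO, KBH(OiPr)3, THF; then buffered H2O2) to methyl (1S,8aS)-4-methoxy-5,5,8a-trimethyl-1-(2-oxoethyl)-1,5,6,7,8,8a-hexahydronaphthalene-2-carboxylate F4. Wittig reaction with 2-(triphenylphosphoranylidene)propanal (toluene, 80 °C) should give methyl (1S,8aS)-4-methoxy-5,5,8a-trimethyl-1-[(2E)-3-methyl-4-oxobut-2-en-1-yl]-1,5,6,7,8,8a-hexahydronaphthalene-2-carboxylate F5, and methylenation with Ph3P=CH2 (THF, 0 °C) should give 17. C9 is still set by the hydroboration.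

**Further compounds**

F1 | step 6 | (S)-1,3,3-trimethyl-2-oxocyclohexane-1-carbaldehyde | O=C[C@@]1(C)C(=O)C(C)(C)CCC1
F2 | step 6 | methyl 2-{hydroxy[(1S)-1,3,3-trimethyl-2-oxocyclohexyl]methyl}-4-methoxybut-3-enoate (diastereomer mixture) | COC=CC(C(=O)OC)C(O)[C@@]1(C)C(=O)C(C)(C)CCC1
F3 | step 7 | methyl (8aR)-1-hydroxy-4-methoxy-5,5,8a-trimethyl-1-[(trimethylsilyl)methyl]-1,5,6,7,8,8a-hexahydronaphthalene-2-carboxylate (C1 epimers) | C[Si](C)(C)CC1(O)C(C(=O)OC)=CC(OC)=C2C(C)(C)CCC[C@@]12C
F4 | step 9 | methyl (1S,8aS)-4-methoxy-5,5,8a-trimethyl-1-(2-oxoethyl)-1,5,6,7,8,8a-hexahydronaphthalene-2-carboxylate | O=CC[C@@H]1C(C(=O)OC)=CC(OC)=C2C(C)(C)CCC[C@@]12C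
F5 | step 9 | methyl (1S,8aS)-4-methoxy-5,5,8a-trimethyl-1-[(2E)-3-methyl-4-oxobut-2-en-1-yl]-1,5,6,7,8,8a-hexahydronaphthalene-2-carboxylate | O=C/C(C)=C/C[C@@H]1C(C(=O)OC)=CC(OC)=C2C(C)(C)CCC[C@@]12C
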